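## Retrosynthetic overview

1. The last bond made is the chain bond between the CH2 on phthalide C3 and the next chain carbon (the former aldehyde carbon). It comes from a 450 nm light-driven radical addition of iodide 11 to the tosylhydrazone of aldehyde 22, followed by loss of sulfinate and N2.
2. Phthalide 11: the benzene ring is built by an Alder–Rickert cycloaddition/ethene extrusion between alkynoate 4 (from (R)-glyceraldehyde acetonide, which supplies C3) and 1,5-dimethoxycyclohexa-1,4-diene. The lactone ring closes when the acetonide is removed.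
3. Spiroketal 22: acetone dimethylhydrazone is alkylated at both α-carbons with epoxide 16 (from (R)-epichlorohydrin) and (R)-propylene oxide. Acid then closes both oxolane rings at once.
4. Ring order: benzene ring, then lactone ring; in the other branch both spiroketal rings together; the two halves are joined last.

Assumption: acid equilibration gives the two C5 epimers of the spiroketal in about equal amounts and they can be separated by chromatography at the stage of 22 (the unwanted one goes back into the acid equilibration); if they co-elute, the pair is carried on and separated by HPLC at the stage of 25.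

## Route

Step 1
Reactants: 1 (R)-2,2-dimethyl-1,3-dioxolane-4-carbaldehyde
Product: 2 (4S)-4-(2,2-dibromoethenyl)-2,2-dimethyl-1,3-dioxolane
Conditions: CBr4, PPh3, Zn, CH2Cl2, 0 °C to rt
Reagents that add atoms: carbon tetrabromide, BrC(Br)(Br)Br
Why: Corey–Fuchs dibromo-olefination with the ylide Ph3P=CBr2 under neutral, Zn-buffered conditions that spare the acetonide; the stereocentre is not touched (R becomes S only through the change in priorities).

Step 2
Reactants: 2 (4S)-4-(2,2-dibromoethenyl)-2,2-dimethyl-1,3-dioxolane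
Product: 4 methyl 3-[(4S)-2,2-dimethyl-1,3-dioxolan-4-yl]prop-2-ynoate, via lithium acetylide 3 (not isolated)
Conditions: n-BuLi (2.1 equiv), THF, −78 °C; then ClCO2Me, −78 to 0 °C
Reagents that add atoms: methyl chloroformate, COC(=O)Cl
Why: Second stage of the Corey–Fuchs alkyne synthesis (elimination and Br–Li exchange) gives acetylide 3, which is C-acylated by the chloroformate; the propargylic stereocentre is not touched.

Step 3
Reactants: 4 methyl 3-[(4S)-2,2-dimethyl-1,3-dioxolan-4-yl]prop-2-ynoate, 5 1,5-dimethoxycyclohexa-1,4-diene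
Product: 10 (3S)-3-(hydroxymethyl)-5,7-dimethoxy-2-benzofuran-1(3H)-one, via conjugated diene 6 (not isolated), via bicyclooctadiene adduct 7 (not isolated), via aryl acetonide ester 8 (not isolated), via diol ester 9 (not isolated)
Conditions: 5 (3 equiv), dichloromaleic anhydride (2 mol%), neat, 190 °C, sealed tube; then 2 M HCl, MeOH, 60 °C
Reagents that add atoms: none
Why: Alder–Rickert reaction: 5 moves into conjugation (6), its methoxy-bearing terminus bonds to the ester-bearing alkyne carbon in a Diels–Alder reaction (7), retro-Diels–Alder loss of ethene gives the 2,4-dimethoxy-6-substituted benzoate 8, and acid then removes the acetonide so that the benzylic hydroxyl of 9 closes the five-membered lactone onto the ortho ester; C3 is the glyceraldehyde carbon and no bond to it is broken.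

Step 4
Reactants: 10 (3S)-3-(hydroxymethyl)-5,7-dimethoxy-2-benzofuran-1(3H)-one
Product: 11 (3S)-3-(iodomethyl)-5,7-dimethoxy-2-benzofuran-1(3H)-one
Conditions: I2, PPh3, imidazole, CH2Cl2, 0 °C to rt
Reagents that add atoms: iodine, [I][I]
Why: Appel-type iodination of the primary alcohol by SN2 at CH2; C3 is not involved.

Step 5
Reactants: 12 2-(3-chloropropyl)-1,3-dioxolane, 13 (R)-epichlorohydrin
Product: 16 2-{4-[(2R)-oxiran-2-yl]butyl}-1,3-dioxolane, via Grignard reagent 14 (not isolated), via chlorohydrin alkoxide 15 (not isolated)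
Conditions: Mg, THF, 65 °C; then 13, CuI (5 mol%), −40 to 0 °C; then NaOH (powder), rt
Reagents that add atoms: none
Why: Grignard formation, CuI-catalysed epoxide opening at the ring CH2 of epichlorohydrin, then base-induced closure of the chlorohydrin onto the CH2Cl carbon; the C–O bond of the stereocentre is never broken, so (R) is kept.

Step 6
Reactants: 17 acetone N,N-dimethylhydrazone, 16 2-{4-[(2R)-oxiran-2-yl]butyl}-1,3-dioxolane, 18 (R)-propylene oxide
Product: 22 5-[(2R,5S,7R)-7-methyl-1,6-dioxaspiro[4.4]nonan-2-yl]pentanal, via mono-alkylated hydrazone 19 (not isolated), via bis-alkylated hydrazone 20 (not isolated), via dihydroxy keto aldehyde 21 (not isolated)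
Conditions: n-BuLi, THF, −78 to 0 °C, then 16; n-BuLi, −78 to 0 °C, then 18 (1.3 equiv), rt; then 2 M HCl, THF, rt
Reagents that add atoms: water, O
Why: Corey–Enders aza-enolate alkylation at the CH2 terminus of each epoxide (first one methyl of the hydrazone, then the other), followed by acid hydrolysis of hydrazone and dioxolane and thermodynamic spiroketalisation of the 1,7-dihydroxy-4-ketone; the two carbinol centres are bought, and the spiro centre forms under their control as a near 1:1 pair of C5 epimers from which (5S)-22 is separated while the other is returned to the acid.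

Step 7
Reactants: 22 5-[(2R,5S,7R)-7-methyl-1,6-dioxaspiro[4.4]nonan-2-yl]pentanal, 11 (3S)-3-(iodomethyl)-5,7-dimethoxy-2-benzofuran-1(3H)-one
Product: 25 (3R)-5,7-dimethoxy-3-{6-[(2R,5S,7R)-7-methyl-1,6-dioxaspiro[4.4]nonan-2-yl]hexyl}-2-benzofuran-1(3H)-one, via tosylhydrazone 23 (not isolated), via tosylhydrazide 24 (not isolated)
Conditions: TsNHNH2, 4 Å MS, THF, rt; then 11 (1.5 equiv), Mn2(CO)10 (10 mol%), (Me3Si)3SiH (slow addition), 2,6-lutidine, 450 nm LEDs, 25 °C; then NaOAc·3H2O, EtOH, 70 °C
Reagents that add atoms: none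
Why: Proposed new method: a traceless radical alkyl–alkyl coupling in which 450 nm homolysis of Mn2(CO)10 gives Mn(CO)5 radicals that abstract iodine from 11, the primary radical adds to the electrophilic C=N carbon of 23 (polarity matched, and no carbon–metal bond is ever formed next to the lactone oxygen), the hydrazinyl radical takes H from (Me3Si)3SiH and the silyl radical carries the chain by abstracting iodine from 11, after which NaOAc expels sulfinate from 24 and the alkyldiazene loses N2 to leave the CH2–CH2 link with C3 and the base-buffered spiroketal untouched; the closest known reactions are the light-driven Mn2(CO)10-mediated addition of primary alkyl iodides to N-acylhydrazones and the photocatalytic C–H alkylation of sulfonylhydrazones with base-induced loss of N2 (a Wolff–Kishner-type reductive coupling), which have not been combined for an unactivated β-acyloxy alkyl iodide and an aliphatic aldehyde tosylhydrazone.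

## Compound list

1 | (R)-2,2-dimethyl-1,3-dioxolane-4-carbaldehyde | O=C[C@H]1COC(C)(C)O1 | starting material
2 | (4S)-4-(2,2-dibromoethenyl)-2,2-dimethyl-1,3-dioxolane | BrC(Br)=C[C@H]1COC(C)(C)O1 | intermediate
3 | lithium [(4S)-2,2-dimethyl-1,3-dioxolan-4-yl]acetylide | [Li]C#C[C@H]1COC(C)(C)O1 | intermediate
4 | methyl 3-[(4S)-2,2-dimethyl-1,3-dioxolan-4-yl]prop-2-ynoate | COC(=O)C#C[C@H]1COC(C)(C)O1 | intermediate
5 | 1,5-dimethoxycyclohexa-1,4-diene | COC1=CCC=C(OC)C1 | starting material
6 | 1,3-dimethoxycyclohexa-1,3-diene | COC1=CC(OC)=CCC1 | intermediate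
7 | methyl 3-[(4S)-2,2-dimethyl-1,3-dioxolan-4-yl]-1,5-dimethoxybicyclo[2.2.2]octa-2,5-diene-2-carboxylate (both bridgehead diastereomers) | COC(=O)C1=C([C@H]2COC(C)(C)O2)C3CCC1(OC)C=C3OC | intermediate
8 | methyl 2-[(4S)-2,2-dimethyl-1,3-dioxolan-4-yl]-4,6-dimethoxybenzoate | COC(=O)c1c(OC)cc(OC)cc1[C@H]1COC(C)(C)O1 | intermediate
9 | methyl 2-[(1S)-1,2-dihydroxyethyl]-4,6-dimethoxybenzoate | COC(=O)c1c(OC)cc(OC)cc1[C@H](O)CO | intermediate
10 | (3S)-3-(hydroxymethyl)-5,7-dimethoxy-2-benzofuran-1(3H)-one | COc1cc(OC)c2c(c1)[C@@H](CO)OC2=O | intermediate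
11 | (3S)-3-(iodomethyl)-5,7-dimethoxy-2-benzofuran-1(3H)-one | COc1cc(OC)c2c(c1)[C@@H](CI)OC2=O | intermediate
12 | 2-(3-chloropropyl)-1,3-dioxolane | ClCCCC1OCCO1 | starting material
13 | (R)-epichlorohydrin, (2R)-2-(chloromethyl)oxirane | ClC[C@H]1CO1 | starting material
14 | [3-(1,3-dioxolan-2-yl)propyl]magnesium chloride | Cl[Mg]CCCC1OCCO1 | intermediate
15 | chloromagnesium alkoxide of (2R)-1-chloro-6-(1,3-dioxolan-2-yl)hexan-2-ol | ClC[C@H](O[Mg]Cl)CCCCC1OCCO1 | intermediate
16 | 2-{4-[(2R)-oxiran-2-yl]butyl}-1,3-dioxolane | O1C[C@H]1CCCCC2OCCO2 | intermediate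
17 | acetone N,N-dimethylhydrazone | CC(C)=NN(C)C | starting material
18 | (R)-propylene oxide, (2R)-2-methyloxirane | C[C@@H]1CO1 | starting material
19 | lithium (5R)-2-(2,2-dimethylhydrazinylidene)-9-(1,3-dioxolan-2-yl)nonan-5-olate | CC(=NN(C)C)CC[C@H](O[Li])CCCCC1OCCO1 | intermediate
20 | dilithium (2R,8R)-5-(2,2-dimethylhydrazinylidene)-12-(1,3-dioxolan-2-yl)dodecane-2,8-diolate | C[C@@H](O[Li])CCC(=NN(C)C)CC[C@H](O[Li])CCCCC1OCCO1 | intermediate
21 | (6R,12R)-6,12-dihydroxy-9-oxotridecanal | O=CCCCC[C@@H](O)CCC(=O)CC[C@@H](C)O | intermediate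
22 | 5-[(2R,5S,7R)-7-methyl-1,6-dioxaspiro[4.4]nonan-2-yl]pentanal | O=CCCCC[C@@H]1CC[C@]2(CC[C@@H](C)O2)O1 | intermediate
23 | (E)-N'-{5-[(2R,5S,7R)-7-methyl-1,6-dioxaspiro[4.4]nonan-2-yl]pentylidene}-4-methylbenzenesulfonohydrazide | Cc1ccc(cc1)S(=O)(=O)N/N=C/CCCC[C@@H]1CC[C@]2(CC[C@@H](C)O2)O1 | intermediate
24 | N'-{1-[(1R)-4,6-dimethoxy-3-oxo-1,3-dihydro-2-benzofuran-1-yl]-6-[(2R,5S,7R)-7-methyl-1,6-dioxaspiro[4.4]nonan-2-yl]hexan-2-yl}-4-methylbenzenesulfonohydrazide (both epimers at the N-bearing carbon) | COc1cc(OC)c2c(c1)[C@@H](CC(CCCC[C@@H]1CC[C@]3(CC[C@@H](C)O3)O1)NNS(=O)(=O)c1ccc(C)cc1)OC2=O | intermediate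
25 | (3R)-5,7-dimethoxy-3-{6-[(2R,5S,7R)-7-methyl-1,6-dioxaspiro[4.4]nonan-2-yl]hexyl}-2-benzofuran-1(3H)-one | COc1cc(OC)c2c(c1)[C@@H](CCCCCC[C@@H]1CC[C@]3(CC[C@@H](C)O3)O1)OC2=O | target

## Step count and risk

Total steps: 7. Longest linear sequence: 5 (steps 1, 2, 3, 4, 7).

Steps most likely to fail:

Step 7 (the new radical coupling). The radical from 11 may be reduced by the silane before it adds to the C=N bond, giving the 3-methyl phthalide. It may also undergo a 1,2-acyloxy shift to a ring-expanded isochromanone radical. Acid from the silyl iodide could re-equilibrate the spiro centre, which is why sieves and lutidine are present. The fallback is polar and uses known chemistry; it sets out from 11 and 22 and comes back to the route at 25. K2CO3 in MeOH opens the lactone of 11 and the alkoxide displaces iodide, giving methyl 2,4-dimethoxy-6-[(2S)-oxiran-2-yl]benzoate F1 with the C–O bond of the stereocentre kept. Aldehyde 22 is reduced with NaBH4 to 5-[(2R,5S,7R)-7-methyl-1,6-dioxaspiro[4.4]nonan-2-yl]pentan-1-ol F2. CBr4 and PPh3 convert this into (2R,5S,7R)-2-(5-bromopentyl)-7-methyl-1,6-dioxaspiro[4.4]nonane F3, and Mg in THF gives {5-[(2R,5S,7R)-7-methyl-1,6-dioxaspiro[4.4]nonan-2-yl]pentyl}magnesium bromide F4. CuI-catalysed opening of F1 at its CH2 carbon gives the bromomagnesium alkoxide of methyl 2-{(1R)-1-hydroxy-7-[(2R,5S,7R)-7-methyl-1,6-dioxaspiro[4.4]nonan-2-yl]heptyl}-4,6-dimethoxybenzoate F5. On warming (TsOH if needed) F5 closes onto the neighbouring hindered ester to give 25. Attack at the benzylic carbon of F1 is the main risk of this path.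

Step 3 (Alder–Rickert and lactonisation in one pot). The alkynoate may decompose at 190 °C, the 1,4-diene may conjugate too slowly, and some six-membered lactone may form through the primary hydroxyl. The fallback builds the arene with a more reactive diene at low temperature; it sets out from 4 and comes back at 8, which is then isolated and put through the acid stage of step 3. Commercial 1-methoxy-1,3-bis(trimethylsilyloxy)buta-1,3-diene adds to 4 in toluene at 80 °C to give methyl 2-[(4S)-2,2-dimethyl-1,3-dioxolan-4-yl]-6-methoxy-4,6-bis(trimethylsilyloxy)cyclohexa-1,4-diene-1-carboxylate F6. On buffered work-up F6 loses methanol and its silyl groups to give methyl 2-[(4S)-2,2-dimethyl-1,3-dioxolan-4-yl]-4,6-dihydroxybenzoate F7. MeI and K2CO3 in acetone methylate both phenols to give 8.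

Step 6 (double alkylation, hydrolysis and spiroketalisation in one pot). The second deprotonation may be incomplete or not fully regioselective, epoxide opening by the aza-enolate may be slow, and the aldehyde may suffer in acid. The fallback is the stepwise keto-lactone route; it sets out from 16 and 18 and comes back at 22 through 21. Methyl acetoacetate with NaOMe in MeOH at 65 °C opens 16 and lactonises to (5R)-3-acetyl-5-[4-(1,3-dioxolan-2-yl)butyl]oxolan-2-one F8. Its dianion (NaH, then n-BuLi, THF, 0 °C) opens 18 at the acetyl carbon to give (5R)-5-[4-(1,3-dioxolan-2-yl)butyl]-3-[(4R)-4-hydroxypentanoyl]oxolan-2-one F9. 2 M HCl at 80 °C hydrolyses the lactone, decarboxylates and cleaves the dioxolane to give 21, which closes to 22.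

## Further compounds

F1 | step 7 | methyl 2,4-dimethoxy-6-[(2S)-oxiran-2-yl]benzoate | COC(=O)c1c(OC)cc(OC)cc1[C@H]1CO1
F2 | step 7 | 5-[(2R,5S,7R)-7-methyl-1,6-dioxaspiro[4.4]nonan-2-yl]pentan-1-ol | OCCCCC[C@@H]1CC[C@]2(CC[C@@H](C)O2)O1
F3 | step 7 | (2R,5S,7R)-2-(5-bromopentyl)-7-methyl-1,6-dioxaspiro[4.4]nonane | BrCCCCC[C@@H]1CC[C@]2(CC[C@@H](C)O2)O1
F4 | step 7 | {5-[(2R,5S,7R)-7-methyl-1,6-dioxaspiro[4.4]nonan-2-yl]pentyl}magnesium bromide | Br[Mg]CCCCC[C@@H]1CC[C@]2(CC[C@@H](C)O2)O1
F5 | step 7 | bromomagnesium alkoxide of methyl 2-{(1R)-1-hydroxy-7-[(2R,5S,7R)-7-methyl-1,6-dioxaspiro[4.4]nonan-2-yl]heptyl}-4,6-dimethoxybenzoate | COC(=O)c1c(OC)cc(OC)cc1[C@H](O[Mg]Br)CCCCCC[C@@H]1CC[C@]2(CC[C@@H](C)O2)O1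
F6 | step 3 | methyl 2-[(4S)-2,2-dimethyl-1,3-dioxolan-4-yl]-6-methoxy-4,6-bis(trimethylsilyloxy)cyclohexa-1,4-diene-1-carboxylate | COC(=O)C1=C([C@H]2COC(C)(C)O2)CC(O[Si](C)(C)C)=CC1(OC)O[Si](C)(C)C
F7 | step 3 | methyl 2-[(4S)-2,2-dimethyl-1,3-dioxolan-4-yl]-4,6-dihydroxybenzoate | COC(=O)c1c(O)cc(O)cc1[C@H]1COC(C)(C)O1
F8 | step 6 | (5R)-3-acetyl-5-[4-(1,3-dioxolan-2-yl)butyl]oxolan-2-one | CC(=O)C1C[C@@H](CCCCC2OCCO2)OC1=O
F9 | step 6 | (5R)-5-[4-(1,3-dioxolan-2-yl)butyl]-3-[(4R)-4-hydroxypentanoyl]oxolan-2-one | C[C@@H](O)CCC(=O)C1C[C@@H](CCCCC2OCCO2)OC1=O
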